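**Strategy.** Everything rests on opening the α-methylene-γ-butyrolactone at its Cα–Cβ bond (C11–C7, germacrane numbering). An acrylate on the lactone oxygen (O8) and a trans-6,7-epoxide are joined by a phosphine-triggered Morita–Baylis–Hillman-type alkylation: the acrylate α-carbon opens the epoxide at C7. The step exploits the contiguous O–C–O triad C6–C7–C8 that frames the lactone ring: anti opening sets C7, closes the trans lactone, returns the exocyclic C11=C13 methylene and frees the C6 hydroxyl for the methacrylate in one operation. The precursor is the acrylate of a Sharpless epoxy alcohol already carrying the 3(2H)-furanone (C10 from (S)-citramalic acid). A Nozaki–Hiyama–Kishi closure of C4–C5 ends the route.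

Key step: step 9

Remark: germacrane numbering is used throughout (C1 furanone C=O, C2 furanone =CH, C3 furanone C–O, C4 the C(=C15H2) carbon, C5 CH(OH), C6 CH(O-methacryloyl), C7 and C8 the lactone ring carbons, C9 CH2, C10 the methyl-bearing quaternary carbon, C11–C13 the methylene lactone); compounds 1, 3 and 9 are taken as commercial.

**Step 1**
Reactants: 1 (S)-citramalic acid
Product: 2 2-[(4S)-2,2,4-trimethyl-5-oxo-1,3-dioxolan-4-yl]acetic acid
Conditions: 2,2-dimethoxypropane, p-TsOH (cat.), rt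
Reagents that add atoms: 2,2-dimethoxypropane COC(C)(C)OC
Why: Acetonide formation on the α-hydroxy acid unit gives the five-membered dioxolanone in preference to the six-membered alternative, which leaves the β-carboxyl (future C8) free and C10 untouched.

**Step 2**
Reactants: 2 2-[(4S)-2,2,4-trimethyl-5-oxo-1,3-dioxolan-4-yl]acetic acid; 3 tert-butyldimethyl(prop-2-yn-1-yloxy)silane
Product: 6 (5S)-5-[(3E)-5-{[tert-butyl(dimethyl)silyl]oxy}-2-oxopent-3-en-1-yl]-2,2,5-trimethyl-1,3-dioxolan-4-one, via acid chloride 4 (not isolated), via alkenylzirconocene 5 (not isolated)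
Conditions: 2, (COCl)2, DMF (cat.), CH2Cl2, 0 °C to rt, evaporate; 3, Cp2Zr(H)Cl, CH2Cl2, rt; combine, CuBr·SMe2 (10 mol %), 0 °C to rt
Reagents that add atoms: oxalyl chloride O=C(Cl)C(=O)Cl (chlorine of 4 only); Schwartz reagent Cl[ZrH](C1C=CC=C1)C1C=CC=C1 (zirconium of 5 only)
Why: syn-Hydrozirconation of the terminal alkyne fixes the E geometry of C6=C7, and copper-catalysed acylation of the alkenylzirconocene by the acid chloride should give the E-enone without touching the dioxolanone.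

**Step 3**
Reactants: 6 (5S)-5-[(3E)-5-{[tert-butyl(dimethyl)silyl]oxy}-2-oxopent-3-en-1-yl]-2,2,5-trimethyl-1,3-dioxolan-4-one
Product: 8 (3S,5S)-5-[(1E)-3-{[tert-butyl(dimethyl)silyl]oxy}prop-1-en-1-yl]-3-hydroxy-3-methyloxolan-2-one, via allylic alcohol 7 (not isolated)
Conditions: (R)-2-methyl-CBS-oxazaborolidine (20 mol %), catecholborane, toluene, −78 °C; then PPTS (cat.), CH2Cl2, rt
Reagents that add atoms: none
Why: Corey–Bakshi–Shibata reduction with the alkenyl arm as the large group should set C8 as S under reagent control, and the new hydroxyl then lactonises onto the activated dioxolanone carbonyl with loss of acetone, which frees the tertiary C10 hydroxyl.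

**Step 4**
Reactants: 8 (3S,5S)-5-[(1E)-3-{[tert-butyl(dimethyl)silyl]oxy}prop-1-en-1-yl]-3-hydroxy-3-methyloxolan-2-one; 9 1,4-bis(trimethylsilyl)buta-1,3-diyne
Product: 11 (6S,8S,9E)-11-{[tert-butyl(dimethyl)silyl]oxy}-6,8-dihydroxy-6-methyl-1-(trimethylsilyl)undec-9-ene-1,3-diyn-5-one, via lithium diynide 10 (not isolated)
Conditions: 9 (3.2 equiv), MeLi·LiBr (3.0 equiv), THF, 0 °C to rt; then 8, THF, −78 to −40 °C; aq. NH4Cl
Reagents that add atoms: methyllithium [Li]C (lithium of 10 only)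
Why: Mono-desilylation gives the lithium diynide, which should add only once to the lactone carbonyl because the lithium lactolate is stable at low temperature (acetylide opening of a lactone to a hydroxy ynone), so C1–C2 is formed and the C8 hydroxyl is released.

**Step 5**
Reactants: 11 (6S,8S,9E)-11-{[tert-butyl(dimethyl)silyl]oxy}-6,8-dihydroxy-6-methyl-1-(trimethylsilyl)undec-9-ene-1,3-diyn-5-one
Product: 13 (2S)-2-[(2S,3E)-5-{[tert-butyl(dimethyl)silyl]oxy}-2-hydroxypent-3-en-1-yl]-5-ethynyl-2-methylfuran-3(2H)-one, via silylethynyl furanone 12 (not isolated)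
Conditions: Ph3PAuNTf2 (2 mol %), CH2Cl2, rt; then K2CO3 (cat.), MeOH, 0 °C
Reagents that add atoms: none
Why: Gold-catalysed 5-endo-dig attack of the tertiary α′-hydroxyl on the ynone β-carbon (C3) should give the 3(2H)-furanone (the C8 hydroxyl would need a seven-membered ring), and methanolysis then removes the alkynyl silyl group.

**Step 6**
Reactants: 13 (2S)-2-[(2S,3E)-5-{[tert-butyl(dimethyl)silyl]oxy}-2-hydroxypent-3-en-1-yl]-5-ethynyl-2-methylfuran-3(2H)-one
Product: 15 (2S)-2-[(2S,3E)-5-{[tert-butyl(dimethyl)silyl]oxy}-2-hydroxypent-3-en-1-yl]-5-(1-iodoethenyl)-2-methylfuran-3(2H)-one, via vinylstannane 14 (not isolated)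
Conditions: Bu3SnH, PdCl2(PPh3)2 (2 mol %), THF, 0 °C; then I2, CH2Cl2, 0 °C
Reagents that add atoms: tributyltin hydride CCCC[SnH](CCCC)CCCC (tin of 14 only); iodine II
Why: Palladium-catalysed syn-hydrostannation should place tin on the alkyne carbon next to the electron-poor furanone (as with ynones and ynoates), and iododestannylation then gives the 1-iodovinyl group at C4 with retention.

**Step 7**
Reactants: 15 (2S)-2-[(2S,3E)-5-{[tert-butyl(dimethyl)silyl]oxy}-2-hydroxypent-3-en-1-yl]-5-(1-iodoethenyl)-2-methylfuran-3(2H)-one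
Product: 16 (2S)-2-{(2S)-2-[(2S,3S)-3-({[tert-butyl(dimethyl)silyl]oxy}methyl)oxiran-2-yl]-2-hydroxyethyl}-5-(1-iodoethenyl)-2-methylfuran-3(2H)-one
Conditions: Ti(OiPr)4 (0.2 equiv), L-(+)-DIPT (0.25 equiv), t-BuOOH, 4 Å MS, CH2Cl2, −20 °C
Reagents that add atoms: tert-butyl hydroperoxide CC(C)(C)OO
Why: Sharpless asymmetric epoxidation in the matched sense, because the (8S)-carbinol is the fast-reacting configuration with L-(+)-tartrate and should give the erythro (6S,7S)-epoxide, while the electron-poor furanone and iodo-diene alkenes are inert.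

**Step 8**
Reactants: 16 (2S)-2-{(2S)-2-[(2S,3S)-3-({[tert-butyl(dimethyl)silyl]oxy}methyl)oxiran-2-yl]-2-hydroxyethyl}-5-(1-iodoethenyl)-2-methylfuran-3(2H)-one
Product: 17 (1S)-1-[(2S,3S)-3-({[tert-butyl(dimethyl)silyl]oxy}methyl)oxiran-2-yl]-2-[(2S)-5-(1-iodoethenyl)-2-methyl-3-oxo-2,3-dihydrofuran-2-yl]ethyl prop-2-enoate
Conditions: acryloyl chloride, iPr2NEt, CH2Cl2, −20 °C
Reagents that add atoms: acryloyl chloride C=CC(=O)Cl
Why: Plain O-acylation of the only free hydroxyl installs C11–C13 on O8 without touching the epoxide.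

**Step 9**
Reactants: 17 (1S)-1-[(2S,3S)-3-({[tert-butyl(dimethyl)silyl]oxy}methyl)oxiran-2-yl]-2-[(2S)-5-(1-iodoethenyl)-2-methyl-3-oxo-2,3-dihydrofuran-2-yl]ethyl prop-2-enoate
Product: 18 (2S)-2-{[(2S,3S)-3-[(1R)-2-{[tert-butyl(dimethyl)silyl]oxy}-1-hydroxyethyl]-4-methylidene-5-oxooxolan-2-yl]methyl}-5-(1-iodoethenyl)-2-methylfuran-3(2H)-one
Conditions: PMe3 (1.0 equiv), t-BuOH, rt, 0.01 M
Reagents that add atoms: none
Why: Proposed new method: PMe3 adds reversibly to the acrylate β-carbon (C13) and the resulting phosphonium ester enolate attacks the epoxide at C7 through its α-carbon (C11); a 1,5-proton shift from C11 to the C6 alkoxide and E1cB loss of PMe3 then return the C11=C13 methylene, so the phosphine is not consumed. The closest known reaction types are the trialkylphosphine-mediated Morita–Baylis–Hillman cyclisation of enones onto tethered epoxides in tert-butanol and the phosphine-catalysed Rauhut–Currier closure of acrylate esters to α-methylene-γ-butyrolactones; what is new is their combination, an acrylate-derived enolate opening an epoxide. The lactone ring (O8–C12–C11–C7–C8) closes in the 5-exo-tet mode. C7 is the only new stereocentre and is set by SN2 inversion, so its configuration follows from the (6S,7S)-epoxide, while C6 keeps its oxygen with retention and C8 is untouched, which gives the trans relation of C6 and C9 on the lactone. The step needs regioselectivity for C7 over C6, secured by the three-atom O8–C12–C11 tether (five- against six-membered ring), and chemoselectivity for the acrylate over the furanone and the iodo-diene, expected because the unhindered acrylate is the best acceptor and any other phosphine addition is reversible and unproductive.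

**Step 10**
Reactants: 18 (2S)-2-{[(2S,3S)-3-[(1R)-2-{[tert-butyl(dimethyl)silyl]oxy}-1-hydroxyethyl]-4-methylidene-5-oxooxolan-2-yl]methyl}-5-(1-iodoethenyl)-2-methylfuran-3(2H)-one
Product: 19 (1R)-2-{[tert-butyl(dimethyl)silyl]oxy}-1-[(2S,3R)-2-{[(2S)-5-(1-iodoethenyl)-2-methyl-3-oxo-2,3-dihydrofuran-2-yl]methyl}-4-methylidene-5-oxooxolan-3-yl]ethyl 2-methylprop-2-enoate
Conditions: methacrylic anhydride, Et3N, DMAP (cat.), CH2Cl2, 0 °C
Reagents that add atoms: methacrylic anhydride C=C(C)C(=O)OC(=O)C(C)=C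
Why: DMAP-catalysed acylation of the only free hydroxyl (C6) installs the methacrylate and at the same time blocks translactonisation onto O6.

**Step 11**
Reactants: 19 (1R)-2-{[tert-butyl(dimethyl)silyl]oxy}-1-[(2S,3R)-2-{[(2S)-5-(1-iodoethenyl)-2-methyl-3-oxo-2,3-dihydrofuran-2-yl]methyl}-4-methylidene-5-oxooxolan-3-yl]ethyl 2-methylprop-2-enoate
Product: 20 (1R)-2-hydroxy-1-[(2S,3R)-2-{[(2S)-5-(1-iodoethenyl)-2-methyl-3-oxo-2,3-dihydrofuran-2-yl]methyl}-4-methylidene-5-oxooxolan-3-yl]ethyl 2-methylprop-2-enoate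
Conditions: HF·pyridine, pyridine, THF, 0 °C
Reagents that add atoms: none
Why: Buffered fluoride desilylation of the primary silyl ether is mildly acidic, so the enoate esters, the methylene lactone and the vinyl iodide should survive and 1,2-acyl migration from O6 to O5 should stay slow.

**Step 12**
Reactants: 20 (1R)-2-hydroxy-1-[(2S,3R)-2-{[(2S)-5-(1-iodoethenyl)-2-methyl-3-oxo-2,3-dihydrofuran-2-yl]methyl}-4-methylidene-5-oxooxolan-3-yl]ethyl 2-methylprop-2-enoate
Product: 21 (1R)-1-[(2S,3R)-2-{[(2S)-5-(1-iodoethenyl)-2-methyl-3-oxo-2,3-dihydrofuran-2-yl]methyl}-4-methylidene-5-oxooxolan-3-yl]-2-oxoethyl 2-methylprop-2-enoate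
Conditions: Dess–Martin periodinane, NaHCO3, CH2Cl2, 0 °C to rt; used crude
Reagents that add atoms: none
Why: Dess–Martin oxidation is neutral and base-free, so the α-acyloxy aldehyde (C5) should form without epimerisation at C6.

**Step 13**
Reactants: 21 (1R)-1-[(2S,3R)-2-{[(2S)-5-(1-iodoethenyl)-2-methyl-3-oxo-2,3-dihydrofuran-2-yl]methyl}-4-methylidene-5-oxooxolan-3-yl]-2-oxoethyl 2-methylprop-2-enoate
Product: 22 CNP0142847.1, (5S,6R,7R,8S,10S)-5-hydroxy-6-methacryloyloxy-1-oxo-3,10-epoxygermacra-2,4(15),11(13)-trien-12,8-olide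
Conditions: CrCl2 (6 equiv), NiCl2 (2 mol %), DMSO/THF, rt, 2 mM (slow addition of 21); aq. sodium serinate work-up
Reagents that add atoms: none
Why: Nozaki–Hiyama–Kishi reaction, in which the C4 alkenylchromium adds only to the aldehyde (esters, lactone and vinylogous ester are inert) and closes the ten-membered carbocycle, and Felkin–Anh attack anti to the C6 acyloxy group should give the 5S carbinol with the C4=C15 methylene in place.

**Compound list**

1 | (S)-citramalic acid, (2S)-2-hydroxy-2-methylbutanedioic acid | C[C@](O)(CC(=O)O)C(=O)O | starting material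
2 | 2-[(4S)-2,2,4-trimethyl-5-oxo-1,3-dioxolan-4-yl]acetic acid | C[C@@]1(CC(=O)O)OC(C)(C)OC1=O | intermediate
3 | tert-butyldimethyl(prop-2-yn-1-yloxy)silane | C#CCO[Si](C)(C)C(C)(C)C | starting material
4 | 2-[(4S)-2,2,4-trimethyl-5-oxo-1,3-dioxolan-4-yl]acetyl chloride | C[C@@]1(CC(=O)Cl)OC(C)(C)OC1=O | intermediate
5 | chlorobis(cyclopentadienyl)[(E)-3-{[tert-butyl(dimethyl)silyl]oxy}prop-1-en-1-yl]zirconium (Cp drawn σ-bonded) | CC(C)(C)[Si](C)(C)OC/C=C/[Zr](Cl)(C1C=CC=C1)C1C=CC=C1 | intermediate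
6 | (5S)-5-[(3E)-5-{[tert-butyl(dimethyl)silyl]oxy}-2-oxopent-3-en-1-yl]-2,2,5-trimethyl-1,3-dioxolan-4-one | C[C@@]1(CC(=O)/C=C/CO[Si](C)(C)C(C)(C)C)OC(C)(C)OC1=O | intermediate
7 | (5S)-5-[(2S,3E)-5-{[tert-butyl(dimethyl)silyl]oxy}-2-hydroxypent-3-en-1-yl]-2,2,5-trimethyl-1,3-dioxolan-4-one | C[C@@]1(C[C@H](O)/C=C/CO[Si](C)(C)C(C)(C)C)OC(C)(C)OC1=O | intermediate
8 | (3S,5S)-5-[(1E)-3-{[tert-butyl(dimethyl)silyl]oxy}prop-1-en-1-yl]-3-hydroxy-3-methyloxolan-2-one | C[C@]1(O)C[C@@H](/C=C/CO[Si](C)(C)C(C)(C)C)OC1=O | intermediate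
9 | 1,4-bis(trimethylsilyl)buta-1,3-diyne | C[Si](C)(C)C#CC#C[Si](C)(C)C | starting material
10 | lithium 4-(trimethylsilyl)buta-1,3-diyn-1-ide | [Li]C#CC#C[Si](C)(C)C | intermediate
11 | (6S,8S,9E)-11-{[tert-butyl(dimethyl)silyl]oxy}-6,8-dihydroxy-6-methyl-1-(trimethylsilyl)undec-9-ene-1,3-diyn-5-one | C[C@](O)(C[C@H](O)/C=C/CO[Si](C)(C)C(C)(C)C)C(=O)C#CC#C[Si](C)(C)C | intermediate
12 | (2S)-2-[(2S,3E)-5-{[tert-butyl(dimethyl)silyl]oxy}-2-hydroxypent-3-en-1-yl]-2-methyl-5-[(trimethylsilyl)ethynyl]furan-3(2H)-one | C[C@@]1(C[C@H](O)/C=C/CO[Si](C)(C)C(C)(C)C)OC(C#C[Si](C)(C)C)=CC1=O | intermediate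
13 | (2S)-2-[(2S,3E)-5-{[tert-butyl(dimethyl)silyl]oxy}-2-hydroxypent-3-en-1-yl]-5-ethynyl-2-methylfuran-3(2H)-one | C[C@@]1(C[C@H](O)/C=C/CO[Si](C)(C)C(C)(C)C)OC(C#C)=CC1=O | intermediate
14 | (2S)-2-[(2S,3E)-5-{[tert-butyl(dimethyl)silyl]oxy}-2-hydroxypent-3-en-1-yl]-2-methyl-5-[1-(tributylstannyl)ethenyl]furan-3(2H)-one | C[C@@]1(C[C@H](O)/C=C/CO[Si](C)(C)C(C)(C)C)OC(C(=C)[Sn](CCCC)(CCCC)CCCC)=CC1=O | intermediate
15 | (2S)-2-[(2S,3E)-5-{[tert-butyl(dimethyl)silyl]oxy}-2-hydroxypent-3-en-1-yl]-5-(1-iodoethenyl)-2-methylfuran-3(2H)-one | C[C@@]1(C[C@H](O)/C=C/CO[Si](C)(C)C(C)(C)C)OC(C(=C)I)=CC1=O | intermediate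
16 | (2S)-2-{(2S)-2-[(2S,3S)-3-({[tert-butyl(dimethyl)silyl]oxy}methyl)oxiran-2-yl]-2-hydroxyethyl}-5-(1-iodoethenyl)-2-methylfuran-3(2H)-one | C[C@@]1(C[C@H](O)[C@@H]2O[C@H]2CO[Si](C)(C)C(C)(C)C)OC(C(=C)I)=CC1=O | intermediate
17 | (1S)-1-[(2S,3S)-3-({[tert-butyl(dimethyl)silyl]oxy}methyl)oxiran-2-yl]-2-[(2S)-5-(1-iodoethenyl)-2-methyl-3-oxo-2,3-dihydrofuran-2-yl]ethyl prop-2-enoate | C[C@@]1(C[C@H](OC(=O)C=C)[C@@H]2O[C@H]2CO[Si](C)(C)C(C)(C)C)OC(C(=C)I)=CC1=O | intermediate
18 | (2S)-2-{[(2S,3S)-3-[(1R)-2-{[tert-butyl(dimethyl)silyl]oxy}-1-hydroxyethyl]-4-methylidene-5-oxooxolan-2-yl]methyl}-5-(1-iodoethenyl)-2-methylfuran-3(2H)-one | C[C@@]1(C[C@@H]2OC(=O)C(=C)[C@H]2[C@@H](O)CO[Si](C)(C)C(C)(C)C)OC(C(=C)I)=CC1=O | intermediate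
19 | (1R)-2-{[tert-butyl(dimethyl)silyl]oxy}-1-[(2S,3R)-2-{[(2S)-5-(1-iodoethenyl)-2-methyl-3-oxo-2,3-dihydrofuran-2-yl]methyl}-4-methylidene-5-oxooxolan-3-yl]ethyl 2-methylprop-2-enoate | C[C@@]1(C[C@@H]2OC(=O)C(=C)[C@H]2[C@@H](OC(=O)C(C)=C)CO[Si](C)(C)C(C)(C)C)OC(C(=C)I)=CC1=O | intermediate
20 | (1R)-2-hydroxy-1-[(2S,3R)-2-{[(2S)-5-(1-iodoethenyl)-2-methyl-3-oxo-2,3-dihydrofuran-2-yl]methyl}-4-methylidene-5-oxooxolan-3-yl]ethyl 2-methylprop-2-enoate | C[C@@]1(C[C@@H]2OC(=O)C(=C)[C@H]2[C@@H](OC(=O)C(C)=C)CO)OC(C(=C)I)=CC1=O | intermediate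
21 | (1R)-1-[(2S,3R)-2-{[(2S)-5-(1-iodoethenyl)-2-methyl-3-oxo-2,3-dihydrofuran-2-yl]methyl}-4-methylidene-5-oxooxolan-3-yl]-2-oxoethyl 2-methylprop-2-enoate | C[C@@]1(C[C@@H]2OC(=O)C(=C)[C@H]2[C@@H](OC(=O)C(C)=C)C=O)OC(C(=C)I)=CC1=O | intermediate
22 | CNP0142847.1, (5S,6R,7R,8S,10S)-5-hydroxy-6-methacryloyloxy-1-oxo-3,10-epoxygermacra-2,4(15),11(13)-trien-12,8-olide | C=C(C)C(=O)O[C@@H]1[C@@H]2C(=C)C(=O)O[C@H]2C[C@]2(C)OC(=CC2=O)C(=C)[C@@H]1O | target

**Step count.** Total: 13 steps. Longest linear sequence: 13 steps (1 to 22); 3 and 9 are bought and enter in steps 2 and 4.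

**Steps most likely to fail**

Step 9 (Proposed new method). The phosphonium enolate of an ester may be protonated by the alcohol solvent faster than it opens the epoxide, so that the acrylate is recovered or oligomerises; alkoxide-mediated translactonisation onto O6 is a second leak. The fallback uses known chemistry, sets out from 16 and returns at 18. Epoxy alcohol 16 is esterified with diethylphosphonoacetic acid (DCC, DMAP, CH2Cl2) to the phosphonoacetate F1. NaH (THF, 0 °C to rt) should close the lactone by the same 5-exo opening of the epoxide at C7 by the stabilised carbanion, giving the α-diethoxyphosphoryl lactone F2, kept as its sodium salt. Aqueous formaldehyde with K2CO3 (Horner–Wadsworth–Emmons methylenation) then gives 18.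

Step 13. Transannular strain in the closing nine-membered oxa-bridged ring may override the Felkin–Anh preference, so that facial selectivity at C5 is poor. The fallback sets out from 21 and returns at 22. The ring-closure product that contains the C5 epimer F3 is oxidised as the mixture (Dess–Martin periodinane, NaHCO3) to the macrocyclic C5 ketone F4. Reagent-controlled Corey–Bakshi–Shibata reduction ((S)-Me-CBS, catecholborane, −78 °C; alkenyl C4 as the large group) should then return the 5S carbinol 22.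

Step 6. Regiochemical leakage of the hydrostannation to the terminal (E)-stannane would give the wrong iodoalkene. The fallback moves the halide precursor into the alkyne building block; it sets out from 8 and returns at 15. (1-Bromoethenyl)trimethylsilane is coupled with ethynylmagnesium bromide (Pd(PPh3)4, THF) to 2-(trimethylsilyl)but-1-en-3-yne F5. Deprotonation with n-BuLi gives its lithium acetylide F6, which is added to lactone 8 as in step 4 to give the hydroxy ynone F7. Gold-catalysed cyclisation as in step 5 gives the 1-(trimethylsilyl)vinyl furanone F8, and ipso-iododesilylation (NIS, MeCN/ClCH2CN, 0 °C) gives 15.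

**Further compounds**

F1 | step 9 | (1S)-1-[(2S,3S)-3-({[tert-butyl(dimethyl)silyl]oxy}methyl)oxiran-2-yl]-2-[(2S)-5-(1-iodoethenyl)-2-methyl-3-oxo-2,3-dihydrofuran-2-yl]ethyl 2-(diethoxyphosphoryl)acetate | C[C@@]1(C[C@H](OC(=O)CP(=O)(OCC)OCC)[C@@H]2O[C@H]2CO[Si](C)(C)C(C)(C)C)OC(C(=C)I)=CC1=O
F2 | step 9 | α-(diethoxyphosphoryl) analogue of 18 (P on C11 in place of the methylene, C11 epimers) | C[C@@]1(C[C@@H]2OC(=O)C(P(=O)(OCC)OCC)[C@H]2[C@@H](O)CO[Si](C)(C)C(C)(C)C)OC(C(=C)I)=CC1=O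
F3 | step 13 | C5 epimer of 22 (5R) | C=C(C)C(=O)O[C@@H]1[C@@H]2C(=C)C(=O)O[C@H]2C[C@]2(C)OC(=CC2=O)C(=C)[C@H]1O
F4 | step 13 | 5-oxo analogue of 22 (macrocyclic C5 ketone) | C=C(C)C(=O)O[C@@H]1[C@@H]2C(=C)C(=O)O[C@H]2C[C@]2(C)OC(=CC2=O)C(=C)C1=O
F5 | step 6 | 2-(trimethylsilyl)but-1-en-3-yne | C#CC(=C)[Si](C)(C)C
F6 | step 6 | lithium 3-(trimethylsilyl)but-3-en-1-yn-1-ide | [Li]C#CC(=C)[Si](C)(C)C
F7 | step 6 | (5S,7S,8E)-10-{[tert-butyl(dimethyl)silyl]oxy}-5,7-dihydroxy-5-methyl-2-(trimethylsilyl)deca-1,8-dien-3-yn-4-one | C[C@](O)(C[C@H](O)/C=C/CO[Si](C)(C)C(C)(C)C)C(=O)C#CC(=C)[Si](C)(C)C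
F8 | step 6 | (2S)-2-[(2S,3E)-5-{[tert-butyl(dimethyl)silyl]oxy}-2-hydroxypent-3-en-1-yl]-2-methyl-5-[1-(trimethylsilyl)ethenyl]furan-3(2H)-one | C[C@@]1(C[C@H](O)/C=C/CO[Si](C)(C)C(C)(C)C)OC(C(=C)[Si](C)(C)C)=CC1=O
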